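**Retrosynthetic overview**
1. 14 ⇒ 13: the C11–OOH/Δ9 unit comes last, from a singlet-oxygen ene reaction on the Δ10 prenyl terminus. This matches the presumed last biosynthetic event.
2. 13 ⇒ 11: both ketones (C2, C8) come from one double dehydrogenation of the 2,8-diol.
3. 11 ⇒ 9 (key step): both oxiranes are closed in one operation on the complete C15 bis(allylic alcohol). The 2-OH steers C3/C4. The 8-OH is a traceless relay for C7 and is erased in step 6.
4. 9 ⇒ 5 + 6: the C8–C9 bond is made by α-selective prenylation of a 2-substituted acrolein, followed by 1,2-reduction of the ring enone.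
5. 5 ⇒ 1 + 2: the carbocycle is bought as (R)-carvone. Ring order: carbocycle (terpene pool) → C7–C14 oxirane → C3–C4 oxirane, the last two in the same flask.

Assumption: bisabolane numbering is used. C1 = CH–O-acyl, C2 = ring C=O, C3(Me)/C4 = ring oxirane, C6 = ring CH bearing the chain, C7/C14 = chain oxirane, C8 = chain C=O, C11 = C–OOH. The presumed biosynthesis is taken as hydroxylated β-bisabolene → epoxidation of Δ3 and Δ7(14) → dehydrogenation at C2/C8 → ene hydroperoxidation of Δ10.

**Step 1**
Reactants: 1 (R)-(−)-carvone; 2 3-methylbutanoic acid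
Product: 3 trans-6-isovaleryloxycarvone (1S,6S)-3-methyl-2-oxo-6-(prop-1-en-2-yl)cyclohex-3-en-1-yl 3-methylbutanoate
Conditions: Mn(OAc)3·2H2O (3 equiv), 2 (10 equiv), PhH, reflux (Dean–Stark)
Reagents that add atoms: 3-methylbutanoic acid (2), CC(C)CC(=O)O
Why: Mn(III)-mediated α′-acyloxylation of an enone (Mn enolate, then carboxylate ligand transfer after acetate/isovalerate exchange) functionalises only C1, and the C1–O bond forms anti to the neighbouring isopropenyl group, so this epimerisable centre settles as the trans-diequatorial 1S ester.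

**Step 2**
Reactants: 3 trans-6-isovaleryloxycarvone
Product: 5 enal (1S,6S)-3-methyl-2-oxo-6-(3-oxoprop-1-en-2-yl)cyclohex-3-en-1-yl 3-methylbutanoate, via allylic alcohol 4 (not isolated)
Conditions: SeO2 (1.2 equiv), 1,4-dioxane, 80 °C
Reagents that add atoms: selenium dioxide, O=[Se]=O
Why: Riley SeO2 allylic oxidation (ene reaction, [2,3]-shift, then a second oxidation) attacks the only electron-rich alkene and takes the methyl group rather than the in-plane C6 methine, giving the 2-substituted acrolein without touching a stereocentre.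

**Step 3**
Reactants: 5 enal; 6 prenyl chloride (1-chloro-3-methylbut-2-ene)
Product: 8 keto carbinol (1S,6S)-6-[(3S)-3-hydroxy-6-methylhepta-1,5-dien-2-yl]-3-methyl-2-oxocyclohex-3-en-1-yl 3-methylbutanoate, via prenylbarium chloride 7 (not isolated)
Conditions: BaI2, Li biphenylide (2 equiv), THF, rt; 6, −78 °C; then 5, −78 °C; 1 M HCl quench
Reagents that add atoms: prenyl chloride (6), CC(C)=CCCl
Why: In this allylbarium carbonyl addition, prenylbarium reacts through its unsubstituted α-carbon and adds 1,2 to the aldehyde much faster than to the hindered enone or the ester, while A(1,3) strain holds C6–H beside the carbonyl oxygen so that attack from the C5 side (away from the C1 ester) should modestly favour the 8S carbinol, and the 8R epimer that also forms is sorted out in step 5.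

**Step 4**
Reactants: 8 keto carbinol
Product: 9 bis(allylic alcohol) (1S,2S,6S)-2-hydroxy-6-[(3S)-3-hydroxy-6-methylhepta-1,5-dien-2-yl]-3-methylcyclohex-3-en-1-yl 3-methylbutanoate
Conditions: NaBH4, CeCl3·7H2O, MeOH, −78 °C
Reagents that add atoms: none
Why: Luche reduction delivers hydride 1,2 along the axial trajectory, as in carvone → cis-carveol, and gives the equatorial 2-OH cis to the side chain and trans to the C1 ester, leaving the ester and alkenes untouched.

**Step 5 (key step)**
Reactants: 9 bis(allylic alcohol)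
Product: 11 bis-epoxy diol (1R,2R,3S,4R,6S)-2-hydroxy-4-{(2R)-2-[(1S)-1-hydroxy-4-methylpent-3-en-1-yl]oxiran-2-yl}-1-methyl-7-oxabicyclo[4.1.0]heptan-3-yl 3-methylbutanoate, via chain monoepoxide 10 (not isolated)
Conditions: Ti(OiPr)4 (0.3 equiv), L-(+)-DIPT (0.36 equiv), TBHP (2.2 equiv, decane), 4 Å MS, CH2Cl2, −20 °C
Reagents that add atoms: tert-butyl hydroperoxide, CC(C)(C)OO
Why: This is a Sharpless asymmetric epoxidation run as a double hydroxyl-directed oxygen transfer, in which L-(+)-tartrate makes the 8S carbinol the fast-reacting epimer and sends oxygen to the Δ7(14) face that gives the erythro 7R,8S epoxy alcohol (the 8R epimer keeps its chain alkene and is removed by chromatography), the Ti-bound 2-OH can deliver oxygen only to its own face of the ring alkene and so places the C3–C4 oxirane cis to the side chain (the tartrate sense is mismatched here, but cyclohexenols discriminate little, so this costs rate and not selectivity), and Δ10, which has no allylic OH, is left alone.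

**Step 6**
Reactants: 11 bis-epoxy diol
Product: 13 diketone (1S,3S,4R,6S)-1-methyl-4-[(2R)-2-(4-methylpent-3-enoyl)oxiran-2-yl]-2-oxo-7-oxabicyclo[4.1.0]heptan-3-yl 3-methylbutanoate, via 8-oxo carbinol 12 (not isolated)
Conditions: DMP (2.5 equiv), NaHCO3, CH2Cl2, 0 °C → rt
Reagents that add atoms: none
Why: Buffered Dess–Martin oxidation converts both epoxy carbinols into α,β-epoxy ketones under near-neutral conditions, so the oxiranes survive, the β,γ-enone is not pulled into conjugation, the relay centres C2 and C8 are erased, and C1 keeps its stable trans arrangement.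

**Step 7**
Reactants: 13 diketone
Product: 14 target (1S,3S,4R,6S)-4-{(2R)-2-[(2E)-4-hydroperoxy-4-methylpent-2-enoyl]oxiran-2-yl}-1-methyl-2-oxo-7-oxabicyclo[4.1.0]heptan-3-yl 3-methylbutanoate
Conditions: O2, TPP (1 mol %), visible light, CH2Cl2, −20 °C; no reductive work-up
Reagents that add atoms: dioxygen, O=O
Why: In the Schenck ene reaction singlet oxygen meets only one electron-rich alkene (Δ10), abstracts a C9–H on the more crowded side (cis effect), moves the double bond into conjugation as the E-enone and leaves the tertiary C11–OOH, with the secondary 10-hydroperoxide regioisomer as the expected by-product to separate and no stereocentre formed or touched.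

**Compound list**
1 | (R)-(−)-carvone | CC1=CC[C@H](CC1=O)C(C)=C | starting material
2 | 3-methylbutanoic acid (isovaleric acid) | CC(C)CC(=O)O | starting material
3 | (1S,6S)-3-methyl-2-oxo-6-(prop-1-en-2-yl)cyclohex-3-en-1-yl 3-methylbutanoate | CC(C)CC(=O)O[C@@H]1C(=O)C(C)=CC[C@H]1C(C)=C | intermediate
4 | (1S,6S)-6-(3-hydroxyprop-1-en-2-yl)-3-methyl-2-oxocyclohex-3-en-1-yl 3-methylbutanoate (not isolated) | CC(C)CC(=O)O[C@@H]1C(=O)C(C)=CC[C@H]1C(=C)CO | intermediate
5 | (1S,6S)-3-methyl-2-oxo-6-(3-oxoprop-1-en-2-yl)cyclohex-3-en-1-yl 3-methylbutanoate | CC(C)CC(=O)O[C@@H]1C(=O)C(C)=CC[C@H]1C(=C)C=O | intermediate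
6 | prenyl chloride (1-chloro-3-methylbut-2-ene) | CC(C)=CCCl | starting material
7 | prenylbarium chloride (not isolated) | CC(C)=CC[Ba]Cl | intermediate
8 | (1S,6S)-6-[(3S)-3-hydroxy-6-methylhepta-1,5-dien-2-yl]-3-methyl-2-oxocyclohex-3-en-1-yl 3-methylbutanoate (8S epimer shown; formed with its 8R epimer) | CC(C)CC(=O)O[C@@H]1C(=O)C(C)=CC[C@H]1C(=C)[C@@H](O)CC=C(C)C | intermediate
9 | (1S,2S,6S)-2-hydroxy-6-[(3S)-3-hydroxy-6-methylhepta-1,5-dien-2-yl]-3-methylcyclohex-3-en-1-yl 3-methylbutanoate (2-OH cis to the chain) | CC(C)CC(=O)O[C@@H]1[C@@H](O)C(C)=CC[C@H]1C(=C)[C@@H](O)CC=C(C)C | intermediate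
10 | (1S,2S,6R)-2-hydroxy-6-{(2R)-2-[(1S)-1-hydroxy-4-methylpent-3-en-1-yl]oxiran-2-yl}-3-methylcyclohex-3-en-1-yl 3-methylbutanoate (not isolated) | CC(C)CC(=O)O[C@@H]1[C@@H](O)C(C)=CC[C@H]1[C@]1([C@@H](O)CC=C(C)C)CO1 | intermediate
11 | (1R,2R,3S,4R,6S)-2-hydroxy-4-{(2R)-2-[(1S)-1-hydroxy-4-methylpent-3-en-1-yl]oxiran-2-yl}-1-methyl-7-oxabicyclo[4.1.0]heptan-3-yl 3-methylbutanoate | CC(C)CC(=O)O[C@@H]1[C@@H](O)[C@@]2(C)O[C@H]2C[C@H]1[C@]1([C@@H](O)CC=C(C)C)CO1 | intermediate
12 | (1R,2R,3S,4R,6S)-2-hydroxy-1-methyl-4-[(2R)-2-(4-methylpent-3-enoyl)oxiran-2-yl]-7-oxabicyclo[4.1.0]heptan-3-yl 3-methylbutanoate (not isolated) | CC(C)CC(=O)O[C@@H]1[C@@H](O)[C@@]2(C)O[C@H]2C[C@H]1[C@]1(C(=O)CC=C(C)C)CO1 | intermediate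
13 | (1S,3S,4R,6S)-1-methyl-4-[(2R)-2-(4-methylpent-3-enoyl)oxiran-2-yl]-2-oxo-7-oxabicyclo[4.1.0]heptan-3-yl 3-methylbutanoate | CC(C)CC(=O)O[C@@H]1C(=O)[C@@]2(C)O[C@H]2C[C@H]1[C@]1(C(=O)CC=C(C)C)CO1 | intermediate
14 | CNP0131119.1 | CC(C)CC(=O)O[C@@H]1C(=O)[C@@]2(C)O[C@H]2C[C@H]1[C@]1(C(=O)/C=C/C(C)(C)OO)CO1 | target

**Totals:** 7 steps in all. The longest linear sequence is 7 steps (1 → 14).

**Steps most likely to fail**

*Step 5 (double epoxidation).* The ring carbinol is mismatched with the tartrate, the diol may tie up titanium, and the 8R epimer limits throughput. The fallback sets out from 5 and rejoins at 13, and it separates the two ring closures.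
- An iminium-catalysed epoxidation of the α-substituted acrolein (diarylprolinol silyl ether of the matching sense, aq. H2O2) sets C7 under catalyst control and gives the epoxy aldehyde F1. The α-methyl ring enone is inert under these conditions.
- Prenylbarium 7 adds to give the epoxy carbinol F2. Its C8 epimers are now irrelevant.
- Luche reduction gives the allylic alcohol diol F3.
- VO(acac)2/TBHP, directed by the 2-OH, closes the ring oxirane to give the bis-epoxy diol epimer mixture F4.
- Dess–Martin oxidation of both carbinols gives 13.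

*Step 3 (α-regioselectivity and chemoselectivity of the barium reagent).* The fallback sets out from 5 and 6 and rejoins at 8. It replaces direct organometallic addition by a sigmatropic prenyl transfer.
- A zinc Barbier reaction of 6 with acetone (γ-attack) gives the donor 2,3,3-trimethylpent-4-en-2-ol F5.
- With 5 and catalytic Sn(OTf)2 or CSA in CH2Cl2 the mixed oxocarbenium ion undergoes a 2-oxonia-Cope rearrangement. This can deliver only the linear prenyl carbinol 8. No epoxide is present at this stage, so the acid is tolerated.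

*Step 2 (SeO2 oxidation: moderate yield, stalling at 4, or Riley attack at C1).* The fallback sets out from 3 and rejoins at 5.
- Ene-type chlorination with HOCl (Ca(OCl)2, CO2, CH2Cl2/H2O) is selective for the isopropenyl group and gives the allylic chloride F6.
- Kornblum oxidation (DMSO, NaHCO3, cat. NaI) converts it into enal 5.

**Further compounds**
F1 | step 5 | (1S,6R)-6-[(2R)-2-formyloxiran-2-yl]-3-methyl-2-oxocyclohex-3-en-1-yl 3-methylbutanoate | CC(C)CC(=O)O[C@@H]1C(=O)C(C)=CC[C@H]1[C@]1(C=O)CO1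
F2 | step 5 | (1S,6R)-6-[(2R)-2-(1-hydroxy-4-methylpent-3-en-1-yl)oxiran-2-yl]-3-methyl-2-oxocyclohex-3-en-1-yl 3-methylbutanoate (C8 epimers) | CC(C)CC(=O)O[C@@H]1C(=O)C(C)=CC[C@H]1[C@]1(C(O)CC=C(C)C)CO1
F3 | step 5 | (1S,2S,6R)-2-hydroxy-6-[(2R)-2-(1-hydroxy-4-methylpent-3-en-1-yl)oxiran-2-yl]-3-methylcyclohex-3-en-1-yl 3-methylbutanoate (C8 epimers) | CC(C)CC(=O)O[C@@H]1[C@@H](O)C(C)=CC[C@H]1[C@]1(C(O)CC=C(C)C)CO1
F4 | step 5 | (1R,2R,3S,4R,6S)-2-hydroxy-4-[(2R)-2-(1-hydroxy-4-methylpent-3-en-1-yl)oxiran-2-yl]-1-methyl-7-oxabicyclo[4.1.0]heptan-3-yl 3-methylbutanoate (C8 epimers) | CC(C)CC(=O)O[C@@H]1[C@@H](O)[C@@]2(C)O[C@H]2C[C@H]1[C@]1(C(O)CC=C(C)C)CO1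
F5 | step 3 | 2,3,3-trimethylpent-4-en-2-ol | C=CC(C)(C)C(C)(C)O
F6 | step 2 | (1S,6S)-6-(3-chloroprop-1-en-2-yl)-3-methyl-2-oxocyclohex-3-en-1-yl 3-methylbutanoate | CC(C)CC(=O)O[C@@H]1C(=O)C(C)=CC[C@H]1C(=C)CCl
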